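**Plan**

- Tetralone numbering is used throughout: C1 ketone, C4 stereocentre, C4a/C8a ring fusion, C7/C8 hydroxyls, ring A the catechol, ring B the ketone ring; the naphthalene is C1' (on C4), C4' (OH), C8' (OMe).
- Retrosynthesis: the C1 ketone goes back to a silyl-protected carbinol and C2–C3 to an alkene, then ring B is cut at C4–C4a and C1–C8a in one [4+2] disconnection.
- Enabling feature: the C7/C8 catechol fused at C4a–C8a is the double enol of the adduct at one C=C bond of ortho-benzoquinone, and C1–C4 with its oxygen is a 1-siloxy-4-naphthylbuta-1,3-diene.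
- Forward: naphthalene-1,5-diol is methylated, brominated para to OH and benzylated; the four-carbon chain is joined by allylation and cross-metathesis with crotonaldehyde and turned into the (E,E)-silyl dienol ether; ring B closes on freshly made ortho-benzoquinone; ring A aromatises by enolisation.
- Stereochemistry: C4 is set in the cycloaddition by a bisoxazoline–Cu(OTf)2 catalyst (face of the bound quinone plus endo approach); the (E,E)-diene makes C1 cis to C4; C1 is later oxidised away and C4 is not touched again.

Key step: step 8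

Assumption: facial control follows the usual quadrant picture of a square-planar bisoxazoline–copper chelate; both enantiomers of the ligand are equally available, and the one that gives adduct 11 is used in step 8.

**Step 1**
Reactants: 1 naphthalene-1,5-diol
Product: 2 5-methoxynaphthalen-1-ol
Conditions: MeI (1.0 equiv), K2CO3, acetone, reflux
Reagents that add atoms: iodomethane, CI
Why: Williamson ether synthesis on the mono-phenoxide with one equivalent of alkylating agent should give the monomethyl ether, separable from diol (recycled) and diether by base extraction and chromatography.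

**Step 2**
Reactants: 2 5-methoxynaphthalen-1-ol
Product: 3 4-bromo-5-methoxynaphthalen-1-ol
Conditions: NBS (1.0 equiv), MeCN, −20 → 0 °C, dark
Reagents that add atoms: N-bromosuccinimide, O=C1CCC(=O)N1Br
Why: electrophilic aromatic bromination should go to the ring bearing the free hydroxyl, which activates far more strongly than methoxy, and in acetonitrile to the position para to OH (C4, peri to OMe).

**Step 3**
Reactants: 3 4-bromo-5-methoxynaphthalen-1-ol
Product: 4 1-(benzyloxy)-4-bromo-5-methoxynaphthalene
Conditions: BnBr, K2CO3, DMF, rt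
Reagents that add atoms: benzyl bromide, BrCc1ccccc1
Why: Williamson benzylation of the naphthoxide is routine and gives an ether that survives every later step up to the final hydrogenolysis.

**Step 4**
Reactants: 4 1-(benzyloxy)-4-bromo-5-methoxynaphthalene
Product: 5 4-(benzyloxy)-8-methoxy-1-(prop-2-en-1-yl)naphthalene
Conditions: CH2=CHCH2SnBu3, Pd(PPh3)4 (5 mol %), DMF, 90 °C
Reagents that add atoms: allyltributylstannane, C=CC[Sn](CCCC)(CCCC)CCCC
Why: Stille coupling (oxidative addition of the aryl bromide to zerovalent palladium, allyl transfer from tin, reductive elimination) runs under neutral conditions and should tolerate both ethers.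

**Step 5**
Reactants: 5 4-(benzyloxy)-8-methoxy-1-(prop-2-en-1-yl)naphthalene; 6 (E)-but-2-enal (crotonaldehyde, 5 equiv)
Product: 7 (E)-4-[4-(benzyloxy)-8-methoxynaphthalen-1-yl]but-2-enal
Conditions: second-generation Grubbs catalyst RuCl2(=CHPh)(PCy3)(H2IMes) (5 mol %), CH2Cl2, 40 °C
Reagents that add atoms: none
Why: olefin cross-metathesis of a terminal allylarene with crotonaldehyde is a well-used route to (E)-4-arylbut-2-enals, driven by loss of a volatile alkene and giving the E-enal under thermodynamic control.

**Step 6**
Reactants: 7 (E)-4-[4-(benzyloxy)-8-methoxynaphthalen-1-yl]but-2-enal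
Product: 8 tert-butyl({(1E,3E)-4-[4-(benzyloxy)-8-methoxynaphthalen-1-yl]buta-1,3-dien-1-yl}oxy)dimethylsilane
Conditions: TBSOTf, Et3N, CH2Cl2, −78 → 0 °C; pentane extraction, filtration through Et3N-deactivated silica
Reagents that add atoms: tert-butyldimethylsilyl trifluoromethanesulfonate, CC(C)(C)[Si](C)(C)OS(=O)(=O)C(F)(F)F
Why: soft enolisation (O-silylation of the enal, then removal of the benzylic γ-proton by the amine) should give the silyl dienol ether, the s-trans enal leading to the 1E bond and conjugation with the arene to the 3E bond.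

**Step 7**
Reactants: 9 benzene-1,2-diol (catechol)
Product: 10 cyclohexa-3,5-diene-1,2-dione (ortho-benzoquinone), kept as a cold filtered solution and used at once
Conditions: Ag2O, Na2SO4, CH2Cl2, −20 °C, dark; cold filtration through Celite
Reagents that add atoms: none
Why: heterogeneous two-electron oxidation of catechol by silver oxide is the classical anhydrous preparation of the parent ortho-quinone and leaves a dry, acid-free solution suited to Lewis-acid catalysis.

**Step 8**
Reactants: 8 tert-butyl({(1E,3E)-4-[4-(benzyloxy)-8-methoxynaphthalen-1-yl]buta-1,3-dien-1-yl}oxy)dimethylsilane (1.1 equiv); 10 ortho-benzoquinone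
Product: 12 (5R,8R)-5-[4-(benzyloxy)-8-methoxynaphthalen-1-yl]-8-[(tert-butyldimethylsilyl)oxy]-5,8-dihydronaphthalene-1,2-diol, via endo ene-dione adduct 11 (not isolated)
Conditions: Cu(OTf)2 (10 mol %), chiral 2,2'-(propane-2,2-diyl)bis(4-tert-butyl-4,5-dihydrooxazole) (11 mol %, enantiomer chosen for the configuration of 12), 4 Å MS, CH2Cl2, −78 °C, slow addition of 10; then Et3N (0.2 equiv), −78 → −20 °C; pH 7 buffer/EDTA work-up under argon
Reagents that add atoms: none
Why: Proposed new method: two-point chelation of the vicinal carbonyls of 10 by the bisoxazoline–Cu(OTf)2 complex lowers the quinone LUMO and occupies the O=C–C=O unit that could otherwise add to the enol ether as a heterodiene, so one C=C bond serves as the 2π partner in a concerted, suprafacial, endo [4+2] cycloaddition with s-cis 8; the closest known reactions are thermal Diels–Alder additions of ortho-benzoquinones as carbon dienophiles to acyclic dienes and bisoxazoline–Cu(OTf)2-catalysed cycloadditions of chelating 1,2-dicarbonyl dienophiles. Ring B closes in one six-membered pericyclic transition state that forms C4–C4a and C1–C8a together; the siloxy donor, outweighing the naphthyl group that the peri methoxy twists out of conjugation, puts the largest HOMO coefficient on C4, which bonds to the quinone β-carbon (C4a) while C1 bonds to the α-carbon (C8a). C4 is set by the ligand, whose tert-butyl groups should leave one face of the bound C=C open, together with the endo approach of the diene beneath the chelated dione; C1 follows as cis to C4 from the (E,E) geometry, and C4a/C8a form cis by suprafacial addition but are transient. Adduct 11 has hydrogens on C8a (alpha to one carbonyl) and C4a (gamma to the other through the remaining C=C), so amine-promoted double enolisation turns ring A into the C7/C8 catechol with no positional choice on an arene. The step needs carbon over hetero addition, β-regiochemistry, endo selectivity and facial selectivity, secured in that order by the chelate, the siloxy group, secondary overlap with the dione and the twofold-symmetric ligand pocket aided by the bulky silyl group. Slow addition of 10 at −78 °C keeps free quinone scarce, which should suppress the uncatalysed pathway, redox exchange with the catechol and acid-induced loss of silanol.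

**Step 9**
Reactants: 12 (5R,8R)-5-[4-(benzyloxy)-8-methoxynaphthalen-1-yl]-8-[(tert-butyldimethylsilyl)oxy]-5,8-dihydronaphthalene-1,2-diol (crude)
Product: 13 {[(1R,4R)-7,8-bis(benzyloxy)-4-[4-(benzyloxy)-8-methoxynaphthalen-1-yl]-1,4-dihydronaphthalen-1-yl]oxy}(tert-butyl)dimethylsilane
Conditions: BnBr, K2CO3, degassed DMF, 0 °C → rt
Reagents that add atoms: benzyl bromide, BrCc1ccccc1
Why: Williamson bis-benzylation of the catecholate under oxygen-free conditions should cap the oxidation-prone diol at once, carbonate being too weak a base to touch the C4–H or the silyl ether.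

**Step 10**
Reactants: 13 {[(1R,4R)-7,8-bis(benzyloxy)-4-[4-(benzyloxy)-8-methoxynaphthalen-1-yl]-1,4-dihydronaphthalen-1-yl]oxy}(tert-butyl)dimethylsilane
Product: 14 {[(1R,4R)-7,8-bis(benzyloxy)-4-[4-(benzyloxy)-8-methoxynaphthalen-1-yl]-1,2,3,4-tetrahydronaphthalen-1-yl]oxy}(tert-butyl)dimethylsilane
Conditions: 2-nitrobenzenesulfonohydrazide, Et3N, CH2Cl2, rt
Reagents that add atoms: none
Why: diimide reduction (concerted syn transfer of two hydrogens to the cis-disubstituted C2=C3 bond) works at room temperature under near-neutral conditions and should leave arenes, benzyl ethers and the benzylic C–O bond alone, which removes the path to a naphthalene.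

**Step 11**
Reactants: 14 {[(1R,4R)-7,8-bis(benzyloxy)-4-[4-(benzyloxy)-8-methoxynaphthalen-1-yl]-1,2,3,4-tetrahydronaphthalen-1-yl]oxy}(tert-butyl)dimethylsilane
Product: 15 (1R,4R)-7,8-bis(benzyloxy)-4-[4-(benzyloxy)-8-methoxynaphthalen-1-yl]-1,2,3,4-tetrahydronaphthalen-1-ol
Conditions: TBAF, AcOH, THF, 0 °C → rt
Reagents that add atoms: none
Why: fluoride-driven desilylation, buffered with acetic acid, should free the secondary benzylic alcohol without affecting benzyl ethers or either stereocentre.

**Step 12**
Reactants: 15 (1R,4R)-7,8-bis(benzyloxy)-4-[4-(benzyloxy)-8-methoxynaphthalen-1-yl]-1,2,3,4-tetrahydronaphthalen-1-ol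
Product: 16 (4R)-7,8-bis(benzyloxy)-4-[4-(benzyloxy)-8-methoxynaphthalen-1-yl]-3,4-dihydronaphthalen-1(2H)-one
Conditions: Dess–Martin periodinane, CH2Cl2, 0 °C → rt
Reagents that add atoms: none
Why: Dess–Martin oxidation of a secondary benzylic alcohol to the aryl ketone is reliable, and C4, not being alpha to the new carbonyl, cannot epimerise by enolisation.

**Step 13**
Reactants: 16 (4R)-7,8-bis(benzyloxy)-4-[4-(benzyloxy)-8-methoxynaphthalen-1-yl]-3,4-dihydronaphthalen-1(2H)-one
Product: 17 (4R)-7,8-dihydroxy-4-(4-hydroxy-8-methoxynaphthalen-1-yl)-3,4-dihydronaphthalen-1(2H)-one (CNP0535815.2)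
Conditions: H2 (1 atm), 10 % Pd/C, EtOAc/MeOH, rt, stopped at three equivalents of H2; argon work-up
Reagents that add atoms: none
Why: palladium-catalysed hydrogenolysis should cleave the three aryl benzyl ethers and spare the methyl ether, and the ketone, hydrogen-bonded to the freed C8 hydroxyl and conjugated with the electron-rich ring, is expected to resist reduction at atmospheric pressure.

**Compound list**

1 | naphthalene-1,5-diol | Oc1cccc2c(O)cccc12 | starting material
2 | 5-methoxynaphthalen-1-ol | COc1cccc2c(O)cccc12 | intermediate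
3 | 4-bromo-5-methoxynaphthalen-1-ol | COc1cccc2c(O)ccc(Br)c12 | intermediate
4 | 1-(benzyloxy)-4-bromo-5-methoxynaphthalene | COc1cccc2c(OCc3ccccc3)ccc(Br)c12 | intermediate
5 | 4-(benzyloxy)-8-methoxy-1-(prop-2-en-1-yl)naphthalene | COc1cccc2c(OCc3ccccc3)ccc(CC=C)c12 | intermediate
6 | (E)-but-2-enal (crotonaldehyde) | C/C=C/C=O | starting material
7 | (E)-4-[4-(benzyloxy)-8-methoxynaphthalen-1-yl]but-2-enal | COc1cccc2c(OCc3ccccc3)ccc(C/C=C/C=O)c12 | intermediate
8 | tert-butyl({(1E,3E)-4-[4-(benzyloxy)-8-methoxynaphthalen-1-yl]buta-1,3-dien-1-yl}oxy)dimethylsilane | COc1cccc2c(OCc3ccccc3)ccc(/C=C/C=C/O[Si](C)(C)C(C)(C)C)c12 | intermediate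
9 | benzene-1,2-diol (catechol) | Oc1ccccc1O | starting material
10 | cyclohexa-3,5-diene-1,2-dione (ortho-benzoquinone) | O=C1C=CC=CC1=O | intermediate
11 | endo adduct: cis-fused 5-[4-(benzyloxy)-8-methoxynaphthalen-1-yl]-8-[(tert-butyldimethylsilyl)oxy]-4a,5,8,8a-tetrahydronaphthalene-1,2-dione, H-4a, H-5, H-8 and H-8a all on one face, aryl-bearing carbon configured as in the target | COc1cccc2c(OCc5ccccc5)ccc([C@H]3C=C[C@@H](O[Si](C)(C)C(C)(C)C)[C@@H]4[C@H]3C=CC(=O)C4=O)c12 | intermediate (not isolated)
12 | (5R,8R)-5-[4-(benzyloxy)-8-methoxynaphthalen-1-yl]-8-[(tert-butyldimethylsilyl)oxy]-5,8-dihydronaphthalene-1,2-diol (cis) | COc1cccc2c(OCc5ccccc5)ccc([C@H]3C=C[C@@H](O[Si](C)(C)C(C)(C)C)c4c3ccc(O)c4O)c12 | intermediate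
13 | {[(1R,4R)-7,8-bis(benzyloxy)-4-[4-(benzyloxy)-8-methoxynaphthalen-1-yl]-1,4-dihydronaphthalen-1-yl]oxy}(tert-butyl)dimethylsilane (cis) | COc1cccc2c(OCc5ccccc5)ccc([C@H]3C=C[C@@H](O[Si](C)(C)C(C)(C)C)c4c3ccc(OCc6ccccc6)c4OCc7ccccc7)c12 | intermediate
14 | {[(1R,4R)-7,8-bis(benzyloxy)-4-[4-(benzyloxy)-8-methoxynaphthalen-1-yl]-1,2,3,4-tetrahydronaphthalen-1-yl]oxy}(tert-butyl)dimethylsilane | COc1cccc2c(OCc5ccccc5)ccc([C@H]3CC[C@@H](O[Si](C)(C)C(C)(C)C)c4c3ccc(OCc6ccccc6)c4OCc7ccccc7)c12 | intermediate
15 | (1R,4R)-7,8-bis(benzyloxy)-4-[4-(benzyloxy)-8-methoxynaphthalen-1-yl]-1,2,3,4-tetrahydronaphthalen-1-ol | COc1cccc2c(OCc5ccccc5)ccc([C@H]3CC[C@@H](O)c4c3ccc(OCc6ccccc6)c4OCc7ccccc7)c12 | intermediate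
16 | (4R)-7,8-bis(benzyloxy)-4-[4-(benzyloxy)-8-methoxynaphthalen-1-yl]-3,4-dihydronaphthalen-1(2H)-one | COc1cccc2c(OCc5ccccc5)ccc([C@H]3CCC(=O)c4c3ccc(OCc6ccccc6)c4OCc7ccccc7)c12 | intermediate
17 | (4R)-7,8-dihydroxy-4-(4-hydroxy-8-methoxynaphthalen-1-yl)-3,4-dihydronaphthalen-1(2H)-one | COc1cccc2c(O)ccc([C@H]3CCC(=O)c4c3ccc(O)c4O)c12 | target

**Step count and risks**

Total: 13 steps. Longest linear sequence: 12 steps (steps 1–6 and 8–13 from naphthalene-1,5-diol); step 7 is a one-step branch from catechol.

Steps most likely to fail: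

1. Step 8 (proposed new method). The bound quinone may react as a heterodiene at the enol ether bond, or add stepwise and rearomatise without ring closure. Facial control may also be eroded by an uncatalysed background reaction, and the product may be lost by redox exchange or by loss of silanol with aromatisation. The fallback moves enantiocontrol from the catalyst to a resolution. It sets out from 8 and 10, which are combined without copper in CH2Cl2 at −40 °C → rt (the known thermal Diels–Alder mode of ortho-benzoquinone with acyclic dienes) and enolised with Et3N to give the racemic cis-catechol F1. Benzylation as in step 9 gives the racemic tribenzyl ether F2, whose enantiomers are separated by preparative chromatography on an amylose tris(3,5-dimethylphenylcarbamate) phase. The (1R,4R) antipode is 13, where the route is rejoined, and the (1S,4S) antipode F3 is set aside.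

2. Step 10. Diimide transfer to an alkene flanked by two substituted carbons may be slow, and the long exposure, like the basic alkylation before it, may allow elimination of silanol and aromatisation with loss of C4. The fallback reverses the order of reduction and protection. It sets out from 12, which is hydrogenated homogeneously (H2 1 atm, RhCl(PPh3)3, benzene/EtOH, rt; no hydrogenolysis of benzyl or benzylic silyl ethers) to the saturated catechol F4. Tribenzylation is unnecessary; bis-benzylation (BnBr, K2CO3, DMF) of the now elimination-proof diol returns to the route at 14.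

3. Step 5. The allyl group may migrate into conjugation with the naphthalene on the ruthenium catalyst, and the allylarene may homodimerise, so that little enal forms.

**Further compounds**

F1 | step 8 | racemic cis-5-[4-(benzyloxy)-8-methoxynaphthalen-1-yl]-8-[(tert-butyldimethylsilyl)oxy]-5,8-dihydronaphthalene-1,2-diol (1:1 mixture of 12 and its enantiomer) | COc1cccc2c(OCc5ccccc5)ccc([C@H]3C=C[C@@H](O[Si](C)(C)C(C)(C)C)c4c3ccc(O)c4O)c12.COc1cccc2c(OCc5ccccc5)ccc([C@@H]3C=C[C@H](O[Si](C)(C)C(C)(C)C)c4c3ccc(O)c4O)c12
F2 | step 8 | racemic cis-{[7,8-bis(benzyloxy)-4-[4-(benzyloxy)-8-methoxynaphthalen-1-yl]-1,4-dihydronaphthalen-1-yl]oxy}(tert-butyl)dimethylsilane (1:1 mixture of 13 and its enantiomer) | COc1cccc2c(OCc5ccccc5)ccc([C@H]3C=C[C@@H](O[Si](C)(C)C(C)(C)C)c4c3ccc(OCc6ccccc6)c4OCc7ccccc7)c12.COc1cccc2c(OCc5ccccc5)ccc([C@@H]3C=C[C@H](O[Si](C)(C)C(C)(C)C)c4c3ccc(OCc6ccccc6)c4OCc7ccccc7)c12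
F3 | step 8 | {[(1S,4S)-7,8-bis(benzyloxy)-4-[4-(benzyloxy)-8-methoxynaphthalen-1-yl]-1,4-dihydronaphthalen-1-yl]oxy}(tert-butyl)dimethylsilane (enantiomer of 13) | COc1cccc2c(OCc5ccccc5)ccc([C@@H]3C=C[C@H](O[Si](C)(C)C(C)(C)C)c4c3ccc(OCc6ccccc6)c4OCc7ccccc7)c12
F4 | step 10 | (5R,8R)-5-[4-(benzyloxy)-8-methoxynaphthalen-1-yl]-8-[(tert-butyldimethylsilyl)oxy]-5,6,7,8-tetrahydronaphthalene-1,2-diol | COc1cccc2c(OCc5ccccc5)ccc([C@H]3CC[C@@H](O[Si](C)(C)C(C)(C)C)c4c3ccc(O)c4O)c12
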